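## Retrosynthetic overview

- The target is cut at both ester C–O bonds: a double Mitsunobu esterification (inversion at C6) joins two molecules of 6-epi-incarvilline to (2E,6E)-2,6-dimethylocta-2,6-dienedioic acid, which comes from geraniol by allylic and terminal oxidation.
- 6-epi-Incarvilline comes from a cis-fused N-Boc bicyclic ketone by LiAlH4 (ketone to alcohol, Boc to N-methyl) and a resolution; the ketone comes from a bicyclic enone by hydrogenation.
- Key disconnection: the C7–C7a bond of a 1,4-diketone, made from a piperidone enamine and 3-bromobutan-2-one acting as an enolonium (α-acyl cation) equivalent, so two natural enolate carbons are joined; aldol condensation then forms C5=C4a.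
- Ring order: the piperidine ring is bought; the cyclopentenone ring is annulated onto it in one flask; no other ring is formed.

Assumption: the racemic piperidone 1, 3-bromobutan-2-one and geraniol count as cheap catalogue chemicals. Compounds 5–7 are racemates drawn as the enantiomer that is carried on, because every stereocentre before the saturated ketone is base-labile and the absolute configuration is therefore fixed by resolution in step 4.

## Route

Step 1
Reactants: 1 tert-butyl 3-methyl-4-oxopiperidine-1-carboxylate (racemic); 2 3-bromobutan-2-one (racemic)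
Product: 5 rac-tert-butyl (4R,7S,7aS)-4,7-dimethyl-6-oxo-1,3,4,6,7,7a-hexahydro-2H-cyclopenta[c]pyridine-2-carboxylate, via enamine 3 (not isolated), via diketone 4 (not isolated)
Conditions: pyrrolidine (1.5 equiv), TsOH (2 mol%), PhMe, reflux, Dean–Stark; evaporate; 2 (1.2 equiv), MeCN, 60 °C; then 2 M aq. KOH, MeOH, 45 °C, stop when 4 is consumed
Reagents that add atoms: none
Why: Stork enamine alkylation in which the α-bromoketone acts as an enolonium equivalent joins C7 to C7a, two carbons that are both natural enolate positions, and the resulting 1,4-diketone closes by intramolecular aldol condensation (C5 onto C4a); all three stereocentres of 4 are α to a carbonyl and equilibrate in base, so 5 is drawn off as the most stable racemic diastereomer (4-methyl equatorial and cis to C7 across the piperidine ring, 7-methyl trans to C1).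

Step 2
Reactants: 5 rac-tert-butyl (4R,7S,7aS)-4,7-dimethyl-6-oxo-1,3,4,6,7,7a-hexahydro-2H-cyclopenta[c]pyridine-2-carboxylate
Product: 6 rac-tert-butyl (4R,4aS,7S,7aR)-4,7-dimethyl-6-oxooctahydro-2H-cyclopenta[c]pyridine-2-carboxylate
Conditions: H2 (1 atm), 10% Pd/C, EtOAc, rt
Reagents that add atoms: none
Why: Heterogeneous hydrogenation of the enone C4a=C5 from the open convex face (the face of H-7a; the other is covered by the folded piperidine ring) delivers H-4a syn to H-4 and H-7a, giving the cis-fused ketone with C4, C4a and C7a as in the target, while the base-labile C7 stays in its stable configuration.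

Step 3
Reactants: 6 rac-tert-butyl (4R,4aS,7S,7aR)-4,7-dimethyl-6-oxooctahydro-2H-cyclopenta[c]pyridine-2-carboxylate
Product: 7 rac-(4R,4aS,6S,7S,7aR)-2,4,7-trimethyloctahydro-1H-cyclopenta[c]pyridin-6-ol (racemic 6-epi-incarvilline)
Conditions: LiAlH4 (4 equiv), THF, 0 °C then reflux; Fieser work-up
Reagents that add atoms: none
Why: LiAlH4 adds hydride to the cyclopentanone from the convex face (also the intrinsic preference of 2-methylcyclopentanones with small hydrides), placing the hydroxyl on the concave face trans to the 7-methyl, and at reflux reduces the Boc carbamate to the N-methyl group (carbamate reduction).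

Step 4
Reactants: 7 rac-(4R,4aS,6S,7S,7aR)-2,4,7-trimethyloctahydro-1H-cyclopenta[c]pyridin-6-ol
Product: 8 (4R,4aS,6S,7S,7aR)-2,4,7-trimethyloctahydro-1H-cyclopenta[c]pyridin-6-ol (6-epi-incarvilline, single enantiomer)
Conditions: O,O′-di-p-toluoyltartaric acid (1.0 equiv; the enantiomer that brings the salt of 8 out of solution), MeOH/acetone, two recrystallisations; then 2 M NaOH, CH2Cl2
Reagents that add atoms: none
Why: Classical resolution by diastereomeric salt crystallisation of the basic tertiary amine; no stereocentre is made, the (4R,4aS,6S,7S,7aR) enantiomer is selected and checked by chiral HPLC and an X-ray structure of the salt.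

Step 5
Reactants: 9 geraniol, (2E)-3,7-dimethylocta-2,6-dien-1-ol
Product: 10 (2E,6E)-2,6-dimethylocta-2,6-diene-1,8-diol
Conditions: SeO2 (0.1 equiv), t-BuOOH (70% aq., 3 equiv), salicylic acid (0.1 equiv), CH2Cl2, rt
Reagents that add atoms: tert-butyl hydroperoxide, CC(C)(C)OO (terminal source of the new hydroxyl O, relayed by selenium dioxide, O=[Se]=O)
Why: Riley allylic oxidation under catalytic SeO2 (ene reaction then [2,3]-sigmatropic shift) hydroxylates the (E)-methyl group of the electron-rich distal trisubstituted alkene with E geometry, while the alkene bearing the allylic alcohol is deactivated.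

Step 6
Reactants: 10 (2E,6E)-2,6-dimethylocta-2,6-diene-1,8-diol
Product: 12 (2E,6E)-2,6-dimethylocta-2,6-dienedioic acid, via dialdehyde 11 (not isolated)
Conditions: TEMPO (0.2 equiv), PhI(OAc)2 (2.4 equiv), CH2Cl2, rt; then t-BuOH/H2O, 2-methyl-2-butene, NaH2PO4, NaClO2, 0 °C to rt
Reagents that add atoms: sodium chlorite NaClO2, [Na+].[O-]Cl=O (one O in each carboxyl group)
Why: TEMPO/PhI(OAc)2 (oxoammonium) oxidation converts both allylic alcohols to the enals without E/Z scrambling and a Pinnick oxidation in the same flask gives the diacid, with 2-methyl-2-butene trapping HOCl so that the alkenes survive.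

Step 7
Reactants: 8 (4R,4aS,6S,7S,7aR)-2,4,7-trimethyloctahydro-1H-cyclopenta[c]pyridin-6-ol (2.2 equiv); 12 (2E,6E)-2,6-dimethylocta-2,6-dienedioic acid (1.0 equiv)
Product: 13 bis[(4R,4aS,6R,7S,7aR)-2,4,7-trimethyloctahydro-1H-cyclopenta[c]pyridin-6-yl] (2E,6E)-2,6-dimethylocta-2,6-dienedioate (target)
Conditions: PPh3 (2.6 equiv), DIAD (2.6 equiv), THF, 0 °C to rt
Reagents that add atoms: none
Why: Double Mitsunobu esterification in which each carboxylate displaces the activated concave hydroxyl by SN2 from the open convex face, inverting C6 from S to R in both amino alcohol units so that each ester ends up cis to the 7-methyl group as in the target.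

## Compound list

1 | tert-butyl 3-methyl-4-oxopiperidine-1-carboxylate (racemic) | CC1CN(CCC1=O)C(=O)OC(C)(C)C | starting material
2 | 3-bromobutan-2-one (racemic) | CC(Br)C(C)=O | starting material
3 | tert-butyl 3-methyl-4-(pyrrolidin-1-yl)-3,6-dihydropyridine-1(2H)-carboxylate (enamine, racemic) | CC1CN(CC=C1N1CCCC1)C(=O)OC(C)(C)C | intermediate (not isolated)
4 | tert-butyl 3-methyl-4-oxo-5-(3-oxobutan-2-yl)piperidine-1-carboxylate (equilibrating stereoisomer mixture) | CC1CN(CC(C(C)C(C)=O)C1=O)C(=O)OC(C)(C)C | intermediate (not isolated)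
5 | rac-tert-butyl (4R,7S,7aS)-4,7-dimethyl-6-oxo-1,3,4,6,7,7a-hexahydro-2H-cyclopenta[c]pyridine-2-carboxylate (enone C4a=C5; one enantiomer drawn) | O=C1C=C2[C@@H](CN(C[C@@H]2C)C(=O)OC(C)(C)C)[C@@H]1C | intermediate
6 | rac-tert-butyl (4R,4aS,7S,7aR)-4,7-dimethyl-6-oxooctahydro-2H-cyclopenta[c]pyridine-2-carboxylate (cis-fused; one enantiomer drawn) | O=C1C[C@@H]2[C@@H](CN(C[C@@H]2C)C(=O)OC(C)(C)C)[C@@H]1C | intermediate
7 | rac-(4R,4aS,6S,7S,7aR)-2,4,7-trimethyloctahydro-1H-cyclopenta[c]pyridin-6-ol (racemate; one enantiomer drawn) | O[C@H]1C[C@@H]2[C@@H](CN(C)C[C@@H]2C)[C@@H]1C | intermediate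
8 | (4R,4aS,6S,7S,7aR)-2,4,7-trimethyloctahydro-1H-cyclopenta[c]pyridin-6-ol (6-epi-incarvilline, single enantiomer) | O[C@H]1C[C@@H]2[C@@H](CN(C)C[C@@H]2C)[C@@H]1C | intermediate
9 | geraniol, (2E)-3,7-dimethylocta-2,6-dien-1-ol | CC(C)=CCC/C(C)=C/CO | starting material
10 | (2E,6E)-2,6-dimethylocta-2,6-diene-1,8-diol | OC/C(C)=C/CC/C(C)=C/CO | intermediate
11 | (2E,6E)-2,6-dimethylocta-2,6-dienedial | O=C/C(C)=C/CC/C(C)=C/C=O | intermediate (not isolated)
12 | (2E,6E)-2,6-dimethylocta-2,6-dienedioic acid | OC(=O)/C(C)=C/CC/C(C)=C/C(=O)O | intermediate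
13 | bis[(4R,4aS,6R,7S,7aR)-2,4,7-trimethyloctahydro-1H-cyclopenta[c]pyridin-6-yl] (2E,6E)-2,6-dimethylocta-2,6-dienedioate | C/C(=C\C(=O)O[C@@H]1C[C@@H]2[C@@H](CN(C)C[C@@H]2C)[C@@H]1C)CC/C=C(\C)C(=O)O[C@@H]1C[C@@H]2[C@@H](CN(C)C[C@@H]2C)[C@@H]1C | target

## Step count and risks

Total steps: 7. Longest linear sequence: 5 (steps 1, 2, 3, 4, 7).

**Step 1 (annulation).** The secondary bromoketone may lose HBr to but-3-en-2-one (then a Michael/Robinson pathway) or alkylate nitrogen. Prolonged base may also move the enone double bond to the tetrasubstituted C7=C7a position, which would lose the C4/C7a relationship, and the diastereomer ratio at C4 may be only moderate. The fallback sets out from 1 (through its enamine 3) and rejoins at 5. Enamine 3 is added to (E)-2-nitrobut-2-ene (MeCN, 0 °C to rt, aqueous AcOH work-up); this is a conjugate addition to a nitroalkene that serves as a different α-acyl cation equivalent and has no leaving group to eliminate. It gives the nitro ketone tert-butyl 3-methyl-5-(3-nitrobutan-2-yl)-4-oxopiperidine-1-carboxylate F1. A buffered reductive Nef reaction (TiCl3, NH4OAc, aq. THF, rt) then unmasks diketone 4, which is isolated here, and brief KOH/MeOH at rt closes it to 5 under milder, separately monitored conditions.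

**Step 4 (resolution).** No salt may crystallise with useful selectivity. The fallback sets out from 6 and rejoins at 8. Racemic ketone 6 is subjected to an enzymatic kinetic resolution with a ketoreductase from a commercial screening panel (NADP+, isopropanol, pH 7 buffer, 30 °C, stopped near half conversion). Only the (4R,4aS,7S,7aR) ketone is reduced, from the convex face, to tert-butyl (4R,4aS,6S,7S,7aR)-6-hydroxy-4,7-dimethyloctahydro-2H-cyclopenta[c]pyridine-2-carboxylate F2. This is separated from the unreacted mirror-image ketone by chromatography and reduced with LiAlH4 (THF, reflux) to 8. In either variant, a small residue of the wrong enantiomer ends up in step 7 mainly as the heterochiral diester, a separable diastereomer.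

**Step 7 (double Mitsunobu).** The second esterification on a hindered secondary alcohol next to a basic amine may stall or give elimination. The fallback sets out from 8 (with 12) and rejoins at 13. Alcohol 8 is converted with MsCl/Et3N (CH2Cl2, 0 °C) into (4R,4aS,6S,7S,7aR)-2,4,7-trimethyloctahydro-1H-cyclopenta[c]pyridin-6-yl methanesulfonate F3. The ring nitrogen sits on the same face as the leaving group and cannot displace it. The dicaesium salt of 12 (12, Cs2CO3, DMF, 50 °C) then displaces the mesylate by SN2 from the convex face, with the same inversion at C6, to give 13.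

## Further compounds

F1 | step 1 | tert-butyl 3-methyl-5-(3-nitrobutan-2-yl)-4-oxopiperidine-1-carboxylate (stereoisomer mixture) | CC1CN(CC(C(C)C(C)[N+](=O)[O-])C1=O)C(=O)OC(C)(C)C
F2 | step 4 | tert-butyl (4R,4aS,6S,7S,7aR)-6-hydroxy-4,7-dimethyloctahydro-2H-cyclopenta[c]pyridine-2-carboxylate | O[C@H]1C[C@@H]2[C@@H](CN(C[C@@H]2C)C(=O)OC(C)(C)C)[C@@H]1C
F3 | step 7 | (4R,4aS,6S,7S,7aR)-2,4,7-trimethyloctahydro-1H-cyclopenta[c]pyridin-6-yl methanesulfonate | CS(=O)(=O)O[C@H]1C[C@@H]2[C@@H](CN(C)C[C@@H]2C)[C@@H]1C
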